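**Plan**

1. Target numbering is that of cyclopenta[c]pyridine: C3 carries the dienyl chain, C5 carries OH/CO2Me, C6 carries Me/OMe, C7 is the ketone, C7a is the pyridine carbon next to it. Retrosynthetic cuts, in order: C3–C1′ (pyridine–diene, Suzuki–Miyaura); C7–C7a (aryl–acyl bond, closes the cyclopentanone ring); C5–C6 (aldol between an aryl glyoxylate and a 2-methoxypropanoate); pyridine C4–C(=O) (lithiation/oxalate).
2. Forward: 5-bromo-2-chloropyridine → 4-pyridyl α-keto ester → open-chain aldol adduct holding both quaternary carbons → cyclopentanone ring closed onto the pyridine → dienyl boronate joined at C3 → silyl ether removed.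
3. Enabling feature: C7 is a ketone between the fully substituted C6 and the aromatic C7a. In the open precursor it is the only one of the two ester carbonyls that lies three atoms from the pyridine carbon that becomes C7a; the C5 ester is geminal to the ring and could only give a four-membered ring. The C7 ester can therefore carry the chiral alkoxide that directs the aldol and lose it in the ring closure, and the ketone formed cannot enolise.
4. Stereochemistry: C6 (S) and C5 (R) come from one aldol step, in which the (−)-8-phenylmenthyl ester screens one face of the chelated enolate and a chair transition state fixes C5 relative to C6. C5′ (S) comes from (S)-2-methylbutan-1-ol. The 1E,3E geometry comes from Wittig and boron-Wittig olefinations and is retained in the coupling.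

Key step: step 4

Assumption: the enolate face screened by the auxiliary is assigned with the usual π-shielding model for 8-phenylmenthyl esters (alkoxy C–H eclipsing the C–OLi bond, phenyl over the enolate); if the opposite sense operated, the enantiomeric alcohol would be used with no other change.

**Route**

Step 1
Reactants: 1 5-bromo-2-chloropyridine; 2 dimethyl oxalate
Product: 4 methyl 2-(5-bromo-2-chloropyridin-4-yl)-2-oxoacetate, via 5-bromo-2-chloro-4-lithiopyridine 3 (not isolated)
Conditions: LDA (1.05 equiv), THF, −78 °C; cannulation into 2 (3 equiv), THF, −78 °C; AcOH, −78 °C → rt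
Reagents that add atoms: none
Why: Directed ortho-lithiation removes the C4 hydrogen (ortho to bromine, the most acidic ring C–H), and inverse addition of the aryllithium to excess oxalate should stop at the α-keto ester because the tetrahedral adduct survives until the cold acetic acid quench (acylation of an aryllithium with a dialkyl oxalate).

Step 2
Reactants: 5 (RS)-2-methoxypropanoic acid; 6 (1R,2S,5R)-5-methyl-2-(2-phenylpropan-2-yl)cyclohexan-1-ol ((−)-8-phenylmenthol)
Product: 7 (1R,2S,5R)-5-methyl-2-(2-phenylpropan-2-yl)cyclohexyl 2-methoxypropanoate (both C2 epimers)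
Conditions: DCC, DMAP (cat.), CH2Cl2, 0 °C → rt
Reagents that add atoms: none
Why: Steglich esterification should acylate the hindered secondary alcohol through the acylpyridinium, and the C2 epimer mixture is of no consequence because that carbon becomes the planar enolate carbon in step 3.

Step 3
Reactants: 7 (1R,2S,5R)-5-methyl-2-(2-phenylpropan-2-yl)cyclohexyl 2-methoxypropanoate; 4 methyl 2-(5-bromo-2-chloropyridin-4-yl)-2-oxoacetate
Product: 10 1-methyl 4-[(1R,2S,5R)-5-methyl-2-(2-phenylpropan-2-yl)cyclohexyl] (2R,3S)-2-(5-bromo-2-chloropyridin-4-yl)-3-methoxy-3-methyl-2-[(triethylsilyl)oxy]butanedioate, via lithium enolate 8 (not isolated), via lithium aldolate 9 (not isolated)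
Conditions: 7 (1.1 equiv), LDA (1.05 equiv), THF, −78 °C; 4, THF, −78 °C; TESOTf (1.3 equiv), −78 → −40 °C; aq. NaHCO3
Reagents that add atoms: triethylsilyl trifluoromethanesulfonate, CC[Si](CC)(CC)OS(=O)(=O)C(F)(F)F
Why: Lithium enolate aldol addition to an α-keto ester: LDA should give the chelated enolate (OMe cis to OLi) whose rear face is screened by the phenyl group of the auxiliary, so bond formation on the open face sets C3 (S), while a Zimmerman–Traxler chair with the pyridyl group equatorial and the lithium-chelating CO2Me group axial sets C2 (R), and TESOTf caps the tertiary lithium alkoxide at −78 °C before retro-aldol can occur.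

Step 4
Reactants: 10 1-methyl 4-[(1R,2S,5R)-5-methyl-2-(2-phenylpropan-2-yl)cyclohexyl] (2R,3S)-2-(5-bromo-2-chloropyridin-4-yl)-3-methoxy-3-methyl-2-[(triethylsilyl)oxy]butanedioate
Product: 13 methyl (5R,6S)-3-chloro-6-methoxy-6-methyl-7-oxo-5-[(triethylsilyl)oxy]-6,7-dihydro-5H-cyclopenta[c]pyridine-5-carboxylate, via arylmagnesium chloride 11 (not isolated), via magnesium hemiketal 12 (not isolated)
Conditions: iPrMgCl·LiCl (1.1 equiv), THF, −15 °C → 25 °C; aq. work-up
Reagents that add atoms: none
Why: Br/Mg exchange should occur only at the C–Br bond (the C–Cl bond of the same ring is inert to iPrMgCl·LiCl), placing magnesium on the pyridine carbon that becomes C7a. That carbon lies three atoms from the auxiliary ester carbonyl, so addition gives hemiketal 12, which collapses with loss of 8-phenylmenthoxide to the aryl ketone; the closest known reaction type is the Parham cyclization (halogen–metal exchange followed by intramolecular acylation by an ester) used for 1-indanones. The cyclopentanone ring C4a–C5–C6–C7–C7a is closed in the 5-exo-trig mode. No stereocentre is formed or touched: C5 and C6 are quaternary and the new ketone has no α-hydrogen (C6 fully substituted, C7a aromatic), so neither enolisation nor a second addition is expected. The step needs chemoselectivity between two ester carbonyls, and the substrate secures it because attack on the C5 methyl ester, geminal to the ring, would require a four-membered ring. The silyl ether keeps the C5 oxygen from becoming an alkoxide that could undergo retro-aldol cleavage, and the covalent C–Mg bond should not trigger the 1,4 O→C silyl shift that an aryllithium could.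

Step 5
Reactants: 14 (S)-2-methylbutan-1-ol; 15 ethyl 2-(triphenyl-λ5-phosphanylidene)propanoate
Product: 17 ethyl (2E,4S)-2,4-dimethylhex-2-enoate, via (S)-2-methylbutanal 16 (not isolated)
Conditions: TEMPO (cat.), PhI(OAc)2 (1.1 equiv), CH2Cl2, 0 °C → rt; then 15 (1.5 equiv), rt
Reagents that add atoms: none
Why: TEMPO/PhI(OAc)2 oxidation gives the aldehyde without base, and the stabilised ylide in the same flask should convert it to the (E)-trisubstituted enoate (Wittig reaction) before the α-stereocentre can epimerise; the C4 configuration comes from the starting alcohol.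

Step 6
Reactants: 17 ethyl (2E,4S)-2,4-dimethylhex-2-enoate
Product: 18 (2E,4S)-2,4-dimethylhex-2-en-1-ol
Conditions: DIBAL-H (2.2 equiv), CH2Cl2, −78 °C; aq. Rochelle salt
Reagents that add atoms: none
Why: Hydride reduction of the conjugated ester by DIBAL-H proceeds in 1,2-fashion to the allylic alcohol and leaves the alkene geometry and the stereocentre untouched.

Step 7
Reactants: 18 (2E,4S)-2,4-dimethylhex-2-en-1-ol
Product: 19 (2E,4S)-2,4-dimethylhex-2-enal
Conditions: MnO2 (activated, excess), CH2Cl2, rt
Reagents that add atoms: none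
Why: Allylic oxidation with MnO2 is selective for the allylic alcohol under neutral heterogeneous conditions, so the γ-stereocentre and the E alkene should be preserved.

Step 8
Reactants: 19 (2E,4S)-2,4-dimethylhex-2-enal; 20 2,2′-methylenebis(4,4,5,5-tetramethyl-1,3,2-dioxaborolane)
Product: 22 2-[(1E,3E,5S)-3,5-dimethylhepta-1,3-dien-1-yl]-4,4,5,5-tetramethyl-1,3,2-dioxaborolane, via lithiated bis(boryl)methane 21 (not isolated)
Conditions: 20, LiTMP, THF, 0 °C; then 19, −78 °C → rt; aq. work-up
Reagents that add atoms: none
Why: Boron-Wittig reaction: the α-boryl carbanion adds 1,2 to the aldehyde and syn B–O elimination from the β-alkoxide should give the trans-alkenyl boronate, so the new double bond is E while the existing alkene and stereocentre are unchanged.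

Step 9
Reactants: 13 methyl (5R,6S)-3-chloro-6-methoxy-6-methyl-7-oxo-5-[(triethylsilyl)oxy]-6,7-dihydro-5H-cyclopenta[c]pyridine-5-carboxylate; 22 2-[(1E,3E,5S)-3,5-dimethylhepta-1,3-dien-1-yl]-4,4,5,5-tetramethyl-1,3,2-dioxaborolane
Product: 23 methyl (5R,6S)-3-[(1E,3E,5S)-3,5-dimethylhepta-1,3-dien-1-yl]-6-methoxy-6-methyl-7-oxo-5-[(triethylsilyl)oxy]-6,7-dihydro-5H-cyclopenta[c]pyridine-5-carboxylate
Conditions: Pd(OAc)2 (5 mol%), SPhos (10 mol%), K3PO4, toluene/H2O (10:1), 60 °C
Reagents that add atoms: none
Why: Suzuki–Miyaura coupling: zerovalent palladium should insert into the C3–Cl bond (a 2-chloropyridine activated by the para ketone) and transmetalation/reductive elimination retain the dienyl geometry, while the silyl ether blocks retro-aldol cleavage of the β-oxy ketone under the basic conditions.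

Step 10
Reactants: 23 methyl (5R,6S)-3-[(1E,3E,5S)-3,5-dimethylhepta-1,3-dien-1-yl]-6-methoxy-6-methyl-7-oxo-5-[(triethylsilyl)oxy]-6,7-dihydro-5H-cyclopenta[c]pyridine-5-carboxylate
Product: 24 methyl (5R,6S)-3-[(1E,3E,5S)-3,5-dimethylhepta-1,3-dien-1-yl]-5-hydroxy-6-methoxy-6-methyl-7-oxo-6,7-dihydro-5H-cyclopenta[c]pyridine-5-carboxylate
Conditions: HF·pyridine, THF/pyridine, 0 °C → rt
Reagents that add atoms: none
Why: Fluoride-mediated desilylation under buffered acidic conditions should cleave the tertiary triethylsilyl ether without forming an alkoxide, so the C5/C6 pair cannot scramble by retro-aldol and the diene is left alone.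

**Compound list**

1 | 5-bromo-2-chloropyridine | Clc1ccc(Br)cn1 | starting material
2 | dimethyl oxalate | COC(=O)C(=O)OC | starting material
3 | 5-bromo-2-chloro-4-lithiopyridine | [Li]c1cc(Cl)ncc1Br | intermediate
4 | methyl 2-(5-bromo-2-chloropyridin-4-yl)-2-oxoacetate | COC(=O)C(=O)c1cc(Cl)ncc1Br | intermediate
5 | (RS)-2-methoxypropanoic acid | CC(OC)C(=O)O | starting material
6 | (1R,2S,5R)-5-methyl-2-(2-phenylpropan-2-yl)cyclohexan-1-ol ((−)-8-phenylmenthol) | O[C@@H]1C[C@H](C)CC[C@H]1C(C)(C)c1ccccc1 | starting material
7 | (1R,2S,5R)-5-methyl-2-(2-phenylpropan-2-yl)cyclohexyl 2-methoxypropanoate (both C2 epimers) | CC(OC)C(=O)O[C@@H]1C[C@H](C)CC[C@H]1C(C)(C)c1ccccc1 | intermediate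
8 | lithium enolate of 7, OMe cis to OLi | CO/C(C)=C(\O[Li])O[C@@H]1C[C@H](C)CC[C@H]1C(C)(C)c1ccccc1 | intermediate
9 | lithium alkoxide of the aldol adduct (2R,3S), the precursor of 10 with OLi in place of OSiEt3 | COC(=O)[C@@](O[Li])(c1cc(Cl)ncc1Br)[C@](C)(OC)C(=O)O[C@@H]1C[C@H](C)CC[C@H]1C(C)(C)c1ccccc1 | intermediate
10 | 1-methyl 4-[(1R,2S,5R)-5-methyl-2-(2-phenylpropan-2-yl)cyclohexyl] (2R,3S)-2-(5-bromo-2-chloropyridin-4-yl)-3-methoxy-3-methyl-2-[(triethylsilyl)oxy]butanedioate | COC(=O)[C@@](O[Si](CC)(CC)CC)(c1cc(Cl)ncc1Br)[C@](C)(OC)C(=O)O[C@@H]1C[C@H](C)CC[C@H]1C(C)(C)c1ccccc1 | intermediate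
11 | arylmagnesium chloride derived from 10 (MgCl in place of Br) | COC(=O)[C@@](O[Si](CC)(CC)CC)(c1cc(Cl)ncc1[Mg]Cl)[C@](C)(OC)C(=O)O[C@@H]1C[C@H](C)CC[C@H]1C(C)(C)c1ccccc1 | intermediate
12 | chloromagnesium hemiketal, the ring-closed adduct of 11 in which C7 carries OMgCl and the 8-phenylmenthyloxy group (C7 configuration undefined) | Clc1cc2c(cn1)C(O[Mg]Cl)(O[C@@H]1C[C@H](C)CC[C@H]1C(C)(C)c1ccccc1)[C@@](C)(OC)[C@@]2(O[Si](CC)(CC)CC)C(=O)OC | intermediate
13 | methyl (5R,6S)-3-chloro-6-methoxy-6-methyl-7-oxo-5-[(triethylsilyl)oxy]-6,7-dihydro-5H-cyclopenta[c]pyridine-5-carboxylate | Clc1cc2c(cn1)C(=O)[C@@](C)(OC)[C@@]2(O[Si](CC)(CC)CC)C(=O)OC | intermediate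
14 | (S)-2-methylbutan-1-ol | CC[C@H](C)CO | starting material
15 | ethyl 2-(triphenyl-λ5-phosphanylidene)propanoate | CCOC(=O)C(C)=P(c1ccccc1)(c1ccccc1)c1ccccc1 | starting material
16 | (S)-2-methylbutanal | CC[C@H](C)C=O | intermediate
17 | ethyl (2E,4S)-2,4-dimethylhex-2-enoate | CC[C@H](C)/C=C(C)/C(=O)OCC | intermediate
18 | (2E,4S)-2,4-dimethylhex-2-en-1-ol | CC[C@H](C)/C=C(C)/CO | intermediate
19 | (2E,4S)-2,4-dimethylhex-2-enal | CC[C@H](C)/C=C(C)/C=O | intermediate
20 | 2,2′-methylenebis(4,4,5,5-tetramethyl-1,3,2-dioxaborolane) | CC1(C)OB(CB2OC(C)(C)C(C)(C)O2)OC1(C)C | starting material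
21 | [bis(4,4,5,5-tetramethyl-1,3,2-dioxaborolan-2-yl)methyl]lithium | [Li]C(B1OC(C)(C)C(C)(C)O1)B1OC(C)(C)C(C)(C)O1 | intermediate
22 | 2-[(1E,3E,5S)-3,5-dimethylhepta-1,3-dien-1-yl]-4,4,5,5-tetramethyl-1,3,2-dioxaborolane | CC[C@H](C)/C=C(C)/C=C/B1OC(C)(C)C(C)(C)O1 | intermediate
23 | methyl (5R,6S)-3-[(1E,3E,5S)-3,5-dimethylhepta-1,3-dien-1-yl]-6-methoxy-6-methyl-7-oxo-5-[(triethylsilyl)oxy]-6,7-dihydro-5H-cyclopenta[c]pyridine-5-carboxylate | CC[C@H](C)/C=C(C)/C=C/c1cc2c(cn1)C(=O)[C@@](C)(OC)[C@@]2(O[Si](CC)(CC)CC)C(=O)OC | intermediate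
24 | methyl (5R,6S)-3-[(1E,3E,5S)-3,5-dimethylhepta-1,3-dien-1-yl]-5-hydroxy-6-methoxy-6-methyl-7-oxo-6,7-dihydro-5H-cyclopenta[c]pyridine-5-carboxylate | CC[C@H](C)/C=C(C)/C=C/c1cc2c(cn1)C(=O)[C@@](C)(OC)[C@@]2(O)C(=O)OC | target

**Step count and risks**

Total step count: 10. Longest linear sequence: 6 steps (14 → 17 → 18 → 19 → 22 → 23 → 24; steps 5 to 10).

Steps most likely to fail:

Step 3. The auxiliary may discriminate poorly between the faces of a tetrasubstituted enolate. The ketone may also add through the other orientation (pyridyl axial), which would make the C5 epimer the main product, and the aldolate may revert before it is silylated. Stereoisomers of 10 are diastereomers and separable, but if the ketone orientation is the wrong one the fallback sets out from 4 and returns at 13. C6 is then taken from the chiral pool by self-regeneration of stereocentres. (2R,5R)-2-tert-Butyl-5-methyl-1,3-dioxolan-4-one F1 would be made from (R)-lactic acid and pivalaldehyde (TsOH cat., pentane, water removal; the cis isomer is used), deprotonated (LDA, THF, −78 °C) and added to 4. The electrophile enters anti to the tert-butyl group, which fixes C6. Because the ring holds the oxygen trans to OLi, this enolate turns the opposite ketone orientation into the required C5/C6 relationship. Silylation in the same flask (TESOTf) would give methyl (2R)-2-(5-bromo-2-chloropyridin-4-yl)-2-[(2R,4S)-2-tert-butyl-4-methyl-5-oxo-1,3-dioxolan-4-yl]-2-[(triethylsilyl)oxy]acetate F2. Br/Mg exchange (iPrMgCl·LiCl, THF) would then close the same ring by attack on the dioxolanone carbonyl, and the acetal falls apart to leave methyl (5R,6S)-3-chloro-6-hydroxy-6-methyl-7-oxo-5-[(triethylsilyl)oxy]-6,7-dihydro-5H-cyclopenta[c]pyridine-5-carboxylate F3. Its tertiary hydroxyl is methylated (NaH, MeI, THF, 0 °C) to give 13.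

Step 4. Acyl substitution at the hindered ester (quaternary α-carbon, bulky alkoxide) may be slow, so that the arylmagnesium is protonated on work-up or reacts between molecules, and iPrMgCl may attack an ester before the exchange is complete. The fallback sets out from 10 and returns at 13. The acyl carbon is taken to the aldehyde level and joined to the ring by palladium catalysis instead of by a carbanion. DIBAL-H (CH2Cl2, −78 °C) should reduce the α-methoxy ester selectively, since the α-methoxy group chelates aluminium while the other ester is shielded by the silyl ether and the bromopyridyl ring. This gives methyl (2R,3S)-2-(5-bromo-2-chloropyridin-4-yl)-3-methoxy-3-methyl-4-oxo-2-[(triethylsilyl)oxy]butanoate F4. Intramolecular palladium-catalysed acylation of the aryl bromide by the aldehyde C–H bond (Pd2(dba)3, rac-BINAP, Cs2CO3, dioxane, 110 °C), a known reaction of aldehydes with a quaternary α-carbon, would give 13 directly.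

Step 8. The basic boryl carbanion may deprotonate enal 19 at the γ-position, which would erode the stereocentre through the dienolate; conjugate addition or incomplete E selectivity are also possible. The fallback sets out from 19 and returns at 22. Seyferth–Gilbert homologation with dimethyl (1-diazo-2-oxopropyl)phosphonate (K2CO3, MeOH, 0 °C → rt) would give (3E,5S)-3,5-dimethylhept-3-en-1-yne F5. Hydroboration with pinacolborane (Cp2ZrHCl cat., Et3N cat., 60 °C) then adds syn and anti-Markovnikov to give 22.

**Further compounds**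

F1 | step 3 | (2R,5R)-2-tert-butyl-5-methyl-1,3-dioxolan-4-one | O=C1O[C@H](C(C)(C)C)O[C@@H]1C
F2 | step 3 | methyl (2R)-2-(5-bromo-2-chloropyridin-4-yl)-2-[(2R,4S)-2-tert-butyl-4-methyl-5-oxo-1,3-dioxolan-4-yl]-2-[(triethylsilyl)oxy]acetate | O=C1O[C@H](C(C)(C)C)O[C@@]1(C)[C@@](c1cc(Cl)ncc1Br)(O[Si](CC)(CC)CC)C(=O)OC
F3 | step 3 | methyl (5R,6S)-3-chloro-6-hydroxy-6-methyl-7-oxo-5-[(triethylsilyl)oxy]-6,7-dihydro-5H-cyclopenta[c]pyridine-5-carboxylate | Clc1cc2c(cn1)C(=O)[C@@](C)(O)[C@@]2(O[Si](CC)(CC)CC)C(=O)OC
F4 | step 4 | methyl (2R,3S)-2-(5-bromo-2-chloropyridin-4-yl)-3-methoxy-3-methyl-4-oxo-2-[(triethylsilyl)oxy]butanoate | COC(=O)[C@@](O[Si](CC)(CC)CC)(c1cc(Cl)ncc1Br)[C@](C)(OC)C=O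
F5 | step 8 | (3E,5S)-3,5-dimethylhept-3-en-1-yne | CC[C@H](C)/C=C(C)/C#C
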